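Carbon numbering used throughout: seven-membered ring C11 (ketone), C2 (methyl-bearing alkene carbon), C3, C4 (carbinol), C5 (ring-fusion CH), C6 (angular quaternary carbon), C10; five-membered ring C5, C6, C7, C8, C9. Names of bicyclic compounds use azulene locants (C1 = C9, C3a = C6, C4 = C10, C5 = C11, C6 = C2, C7 = C3, C8 = C4, C8a = C5).

## The problem

The target is a trans-fused bicyclo[5.3.0]decane of the daucane type. Its seven-membered ring carries the C11 ketone, the C2–C3 alkene with the C2 methyl group and the C4 carbinol; its five-membered ring carries at C9 the isopropyl group and the 4-hydroxybenzoate. Four contiguous stereocentres must be set, C4 (S), C5 (S), C6 (R) and C9 (R). C6 and C9 are fully substituted and cannot be corrected once made, C5 is adjustable only while C4 is a ketone, and C4 can be left to a late reduction. C9 is the one centre that can be made on its own by asymmetric catalysis, so it has to control C6 across C5; C6 and C9 together then decide the faces of C5 and C4, whose hydrogen and hydroxyl both lie opposite the angular methyl and the C9 oxygen. The 4-hydroxy-enone, the free phenol and a tertiary ester beside a free secondary hydroxyl (acyl shift from the C9 oxygen to the C4 oxygen in base) will not survive rough treatment. Any intermediate with a C4 ketone beta to the C9 oxygen can also lose that oxygen by elimination, and the ester itself must be formed on a tertiary alcohol flanked by isopropyl and the ring fusion. The enabling feature is that the oxygens on C4 and C11 flank the C2–C3 alkene as the ketone and ether bridge do in a 3-oxidopyrylium–alkene adduct, and that C5 and C6 are joined through C9–C8–C7, a three-carbon chain that can tether the alkene so that one cycloaddition closes both carbocycles.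

## Retrosynthesis

**Ester and silyl groups (27 ← 26 ← 22 + 25).** The acyl–oxygen bond at C9 and two Si–O bonds are cut last. The phenol and the C4 hydroxyl are both held as tert-butyldimethylsilyl ethers, so one buffered fluoride treatment frees them without ever forming a C4 alkoxide next to the tertiary ester. Acylating the diol directly would put the acyl group on C4, so the C4 oxygen must be masked in 22. The forward step asks a hindered tertiary lithium alkoxide to take the acid chloride 25 in the presence of the C11 ketone.

**Oxidation levels at C4 and C11 (22 ← 21 ← 20 ← 19).** No skeletal bond is cut; the C4–H bond is traced to a hydride and the C11 carbonyl to an alcohol. In 19 the C11 hydroxyl is the only oxidisable one because the C9 alcohol is tertiary. In the enedione 20 the C4 ketone is the only one beta to that alcohol. Oxidation followed by hydroxyl-directed reduction therefore exchanges the two oxygen functions with no protecting group at C11. The neighbouring choice (protect C11, reduce C4, protect C4, unmask and oxidise C11) costs more operations, and an external hydride would be steered by the angular methyl to the wrong face of C4. The forward reaction needs the C9 hydroxyl to deliver hydride from its own face.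

**Ether bridge (19 ← 18 ← 17).** The C5–H bond is traced to the C5–O bond of an oxygen bridge that lies alpha to the C4 ketone. Reductive cleavage keeps the oxygen on C11 and turns C5 into an enolate carbon. The forward step must protonate C5 on the face the oxygen leaves, which gives the trans ring fusion.

**Both rings (17 ← 16 ← 15).** The C5–C6 and C10–C11 bonds are cut together. This removes both carbocycles and three stereocentres and leaves the monocyclic acetoxypyranone 15 with a single stereocentre, C9. Closing the rings one at a time would need a separate seven-membered ring closure and a separate construction of quaternary C6. The forward (5+2) cycloaddition must choose the pyrylium face that puts the C6 methyl cis to the C9 oxygen.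

**Pyranone (15 ← 14 ← 13).** The pyranone is the oxidative ring expansion product of the furyl carbinol 13. The carbinol carbon becomes C5 and is planar in the ylide 16, so its configuration need not be controlled.

**Furan–carbinol bond (13 ← 8 + 10; 10 ← 9).** The bond between furan C2 and the carbinol carbon is cut to the aldehyde 8 and a metalated furan. The methyl group must end up at furan C4. Direct metalation of 3-methylfuran 9 is not reliably selective for the position remote from the methyl group. Bromination of 9 at the position next to the methyl gives 10, which can be deprotonated only at the wanted carbon; the bromine is exchanged for hydrogen in the same flask.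

**C9 building block (8 ← 7 ← 6 ← 4 + 5; 4 ← 3 ← 1 + 2).** The C7–C8 bond is cut to the epoxy alcohol 4 and the 2-methylallyl Grignard reagent 5. C9 comes from asymmetric epoxidation of the 2-substituted allylic alcohol 3, itself made from 1 and 2. The alternative source of C9, alkylating the enolate of a chiral alpha-hydroxy-acid acetal with an unactivated homoallylic halide, pairs a hindered enolate with a poor electrophile and was set aside. The aldehyde 8 has no alpha hydrogen, so C9 cannot be lost on the way.

**Acyl donor (25 ← 24 ← 23).** The silyl-protected acid chloride 25 comes from 4-hydroxybenzoic acid 23 in two operations.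

## Roads not taken

**Alternative 1:** The cut is through C2–C3 and C6–C10, giving the dienyl ketal A1 and the siloxyvinyl diazoester A2. In the forward direction a chiral dirhodium carboxylate such as Rh2(S-DOSP)4 would cyclopropanate the terminal alkene of A1, and the cis-divinylcyclopropane would undergo Cope rearrangement to the cycloheptadiene A3.
- Merits: it is convergent, the catalyst sets quaternary C6, and C11 arrives oxygenated with C9 as a masked ketone.
- Weak points for this target: C2 carries an ester where a methyl group is needed. The C2–C3 alkene must be moved into place. The C4–C5 alkene must be hydrated with control of two centres. The isopropyl group must be added late to a hindered, enolisable C9 ketone from one face, which creates the tertiary alcohol at the end.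
- Comparison: this road is better in enantiocontrol of C6, which a catalyst decides rather than a substrate. The chosen plan sets against this that the C2 methyl, the C2–C3 alkene, both ring oxygens and the finished C9 centre are all in place after the cycloaddition, so fewer corrections follow.

**Alternative 2:** The cut is through C6–C10 and C4–C5, with the seven-membered ring closed later at C2–C11. In the forward direction, copper-catalysed asymmetric addition of a 1-silylvinyl aluminium reagent to 3-methylcyclopent-2-en-1-one A4 gives an aluminium enolate that is trapped by (Z)-3-iodobut-2-enal A5 to give A6.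
- Merits: C6 is set by the catalyst. C5 is set by enolate alkylation geometry and not by protonation. C4 arrives at the alcohol level, so no exchange of oxidation levels is needed.
- Weak points: the seven-membered ring is still open and needs several functional-group operations and a medium-ring closure. The aldehyde face in the aldol step is not secured. A5 is sensitive. The C9 ketone is beta to the C4 hydroxyl (retro-aldol), and isopropyl must again be added late.
- Comparison: in the control of C5 and in the oxidation level of C4 this road is better. The chosen plan sets against this the closure of both rings in one step and a C9 centre made before any ring exists.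

**Alternative 3:** The cut is through the C6–methyl bond and C5–C9. In the forward direction, copper-catalysed conjugate addition of a methyl group from an aluminium reagent to the cycloheptenone A7 gives an enolate that adds to the pendant isopropyl ketone and closes the five-membered ring to A8.
- Merits: C6, C5 and C9 are made in one step, the tertiary carbinol with its isopropyl group is formed directly, and the trans fusion comes from the cyclisation.
- Weak points: the seven-membered ring arrives bare. The C2 methyl, the C2–C3 alkene and the C11 oxygen are all missing and would have to be installed by a long series of dehydrogenation, conjugate addition and remote oxidation steps starting from the C4 ketone. The aldol onto a hindered ketone is reversible, and the C9 configuration is not secured.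
- Comparison: for the five-membered ring and C5 this road is as good or better. The chosen plan sets against this that the functionality of the seven-membered ring, the sensitive half of the target, comes directly from the pyranone.

Key step: step 10

Assumption: metalation of 3-methylfuran is taken to be unselective or to favour the carbon next to the methyl group, so the 2,4-substitution pattern is secured with a bromine block.

## Route

Step 1
Reactants: 1 prop-2-yn-1-ol; 2 isopropylmagnesium chloride
Product: 3 3-methyl-2-methylidenebutan-1-ol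
Conditions: 2 (3 equiv), CuI (10 mol%), THF/Et2O, 0 °C to rt; aq. NH4Cl
Reagents that add atoms: none
Why: Copper-catalysed carbomagnesiation of the propargylic magnesium alkoxide puts the alkyl group on the internal alkyne carbon through a five-membered alkenylmagnesium chelate, which is protonated on work-up; this is a standard entry to 2-substituted allylic alcohols.

Step 2
Reactants: 3 3-methyl-2-methylidenebutan-1-ol
Product: 4 [(2R)-2-(propan-2-yl)oxiran-2-yl]methanol
Conditions: Ti(OiPr)4 (10 mol%), D-(−)-diisopropyl tartrate (12 mol%), t-BuOOH, 4 Å sieves, CH2Cl2, −20 °C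
Reagents that add atoms: tert-butyl hydroperoxide, CC(C)(C)OO
Why: Sharpless asymmetric epoxidation of a 2-substituted allylic alcohol; the D-(−)-tartrate complex should deliver oxygen to the alkene face that gives the R epoxide, which becomes C9 of the target. Catalytic loading with sieves limits opening of the sensitive 2,2-disubstituted epoxy alcohol.

Step 3
Reactants: 4 [(2R)-2-(propan-2-yl)oxiran-2-yl]methanol; 5 (2-methylprop-2-en-1-yl)magnesium chloride
Product: 6 (2R)-5-methyl-2-(propan-2-yl)hex-5-ene-1,2-diol
Conditions: 5 (3 equiv), CuI (10 mol%), THF, −40 to 0 °C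
Reagents that add atoms: none
Why: Copper-catalysed Grignard opening of the epoxide by SN2 attack at the unsubstituted carbon; the first equivalent only deprotonates the hydroxyl and the C9 centre is not touched.

Step 4
Reactants: 6 (2R)-5-methyl-2-(propan-2-yl)hex-5-ene-1,2-diol
Product: 7 (2R)-5-methyl-2-(propan-2-yl)-1,2-bis(triethylsilyloxy)hex-5-ene
Conditions: TESOTf (2.5 equiv), 2,6-lutidine, CH2Cl2, −78 to 0 °C
Reagents that add atoms: triethylsilyl trifluoromethanesulfonate, CC[Si](CC)(CC)OS(=O)(=O)C(F)(F)F
Why: Silylation with a silyl triflate, which is reactive enough for the hindered tertiary hydroxyl.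

Step 5
Reactants: 7 (2R)-5-methyl-2-(propan-2-yl)-1,2-bis(triethylsilyloxy)hex-5-ene
Product: 8 (2R)-5-methyl-2-(propan-2-yl)-2-(triethylsilyloxy)hex-5-enal
Conditions: (COCl)2, DMSO, CH2Cl2, −78 to −40 °C; Et3N, to 0 °C
Reagents that add atoms: none
Why: Swern oxidation applied to the bis-silyl ether: the primary triethylsilyl ether is cleaved by the chlorosulfonium salt and oxidised to the aldehyde, while the tertiary silyl ether is too hindered to react. The aldehyde has no alpha hydrogen and cannot epimerise.

Step 6
Reactants: 9 3-methylfuran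
Product: 10 2-bromo-3-methylfuran
Conditions: NBS, DMF, 0 °C to rt, dark
Reagents that add atoms: N-bromosuccinimide, O=C1CCC(=O)N1Br
Why: Electrophilic bromination of the furan; attack at C2 next to the methyl group gives the better stabilised cation, so bromine blocks the position that must stay free of the side chain.

Step 7
Reactants: 10 2-bromo-3-methylfuran; 8 (2R)-5-methyl-2-(propan-2-yl)-2-(triethylsilyloxy)hex-5-enal
Product: 13 (2R)-5-methyl-1-(4-methylfuran-2-yl)-2-(propan-2-yl)-2-(triethylsilyloxy)hex-5-en-1-ol (both C1 epimers), via lithiated bromofuran 11 (not isolated), via bromofuryl alkoxide 12 (not isolated)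
Conditions: LiN(iPr)2, THF, −78 °C; 8, −78 °C; t-BuLi (3.3 equiv), −78 °C; MeOH then aq. NH4Cl, −78 °C
Reagents that add atoms: none
Why: Deprotonation of a 2-bromofuran at its only free alpha position, 1,2-addition of the furyllithium to a non-enolisable aldehyde, then bromine–lithium exchange and protonation in the same flask. The new carbinol centre forms as a mixture, which does not matter because this carbon becomes planar in the ylide.

Step 8
Reactants: 13 (2R)-5-methyl-1-(4-methylfuran-2-yl)-2-(propan-2-yl)-2-(triethylsilyloxy)hex-5-en-1-ol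
Product: 14 2-[(3R)-2,6-dimethyl-3-(triethylsilyloxy)hept-6-en-3-yl]-6-hydroxy-5-methyl-2H-pyran-3(6H)-one (mixture at ring C2 and C6)
Conditions: NBS (1.05 equiv), NaHCO3, NaOAc, THF/H2O (4:1), 0 °C
Reagents that add atoms: water, O
Why: Achmatowicz rearrangement: bromonium attack on the furan, hydration, opening to the ene-dione and closure of the carbinol oxygen onto the aldehyde. The furan is far more nucleophilic than the isolated alkene, so one equivalent of NBS at 0 °C should spare the tether.

Step 9
Reactants: 14 2-[(3R)-2,6-dimethyl-3-(triethylsilyloxy)hept-6-en-3-yl]-6-hydroxy-5-methyl-2H-pyran-3(6H)-one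
Product: 15 6-acetoxy-2-[(3R)-2,6-dimethyl-3-(triethylsilyloxy)hept-6-en-3-yl]-5-methyl-2H-pyran-3(6H)-one (mixture at ring C2 and C6)
Conditions: Ac2O, pyridine, DMAP (cat.), CH2Cl2, 0 °C
Reagents that add atoms: acetic anhydride, CC(=O)OC(C)=O
Why: Acylation of the anomeric hydroxyl; both ring acetal centres are lost in the next step, so the mixture is of no consequence.

Step 10
Reactants: 15 6-acetoxy-2-[(3R)-2,6-dimethyl-3-(triethylsilyloxy)hept-6-en-3-yl]-5-methyl-2H-pyran-3(6H)-one
Product: 17 (1R,3aR,5S,8aS)-3a,6-dimethyl-1-(propan-2-yl)-1-(triethylsilyloxy)-2,3,3a,4-tetrahydro-1H-5,8a-epoxyazulen-8(5H)-one, via oxidopyrylium ylide 16 (not isolated)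
Conditions: DBU (1.5 equiv), MeCN (0.01 M), rt to 60 °C
Reagents that add atoms: none
Why: DBU removes the ring proton alpha to the ketone and acetate leaves (E1cB), giving the 3-oxidopyrylium 16, a six-electron carbonyl-ylide-type dipole that adds suprafacially across the tethered alkene through the two carbons next to its ring oxygen in a concerted, thermally allowed (5+2) cycloaddition. The closest known reaction type is the intramolecular 3-oxidopyrylium–alkene cycloaddition of 2-(pent-4-enyl) acetoxypyranones to oxygen-bridged bicyclo[5.3.0]decenones. The five-membered ring closes at C5–C6 through the three-carbon tether in the fused mode, the only one a three-atom link allows, which also fixes the regiochemistry; the seven-membered carbocycle closes at C10–C11 from the five pyrylium carbons and the two alkene carbons. C5, C6 and C11 are created together: the oxolane formed by the bridge oxygen and the new cyclopentane must be cis-fused, so the C6 methyl is forced anti to the bridge, and C11 follows from the bridge itself. The only open selectivity is the pyrylium face, and C9 decides it: with C8 held above the ring plane, one remaining C9 substituent must lie beside the oxido oxygen and the other beside the unsubstituted ring oxygen; allylic 1,3-strain should place the compact silyloxy oxygen beside the oxido oxygen and the branched isopropyl group beside the ring oxygen, which leads to the isomer with the C9 oxygen cis to the C6 methyl. The short tether should let the unactivated 1,1-disubstituted alkene outrun dimerisation of the ylide at high dilution.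

Step 11
Reactants: 17 (1R,3aR,5S,8aS)-3a,6-dimethyl-1-(propan-2-yl)-1-(triethylsilyloxy)-2,3,3a,4-tetrahydro-1H-5,8a-epoxyazulen-8(5H)-one
Product: 18 (1R,3aR,5S,8aR)-5-hydroxy-3a,6-dimethyl-1-(propan-2-yl)-1-(triethylsilyloxy)-2,3,3a,4,5,8a-hexahydroazulen-8(1H)-one
Conditions: SmI2 (2.2 equiv), THF/MeOH (10:1), −78 °C
Reagents that add atoms: none
Why: Reductive cleavage of an alpha-alkoxy ketone: two electrons enter the C4 carbonyl and the aligned C5–O bond is expelled, leaving a trivalent samarium dienolate and the C11 alkoxide. Methanol held at the samarium alkoxide on C11 sits on the face the oxygen has just left and should return the proton to C5 there, which gives the trans ring fusion.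

Step 12
Reactants: 18 (1R,3aR,5S,8aR)-5-hydroxy-3a,6-dimethyl-1-(propan-2-yl)-1-(triethylsilyloxy)-2,3,3a,4,5,8a-hexahydroazulen-8(1H)-one
Product: 19 (1R,3aR,5S,8aR)-1,5-dihydroxy-3a,6-dimethyl-1-(propan-2-yl)-2,3,3a,4,5,8a-hexahydroazulen-8(1H)-one
Conditions: HF·pyridine, pyridine/THF, 0 °C to rt
Reagents that add atoms: none
Why: Fluoride-assisted cleavage of the Si–O bond under buffered acidic conditions, which avoid the retro-aldol and beta-elimination that a basic fluoride source could start at the beta-hydroxy ketone.

Step 13
Reactants: 19 (1R,3aR,5S,8aR)-1,5-dihydroxy-3a,6-dimethyl-1-(propan-2-yl)-2,3,3a,4,5,8a-hexahydroazulen-8(1H)-one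
Product: 20 (1R,3aR,8aR)-1-hydroxy-3a,6-dimethyl-1-(propan-2-yl)-1,2,3,3a,4,8a-hexahydroazulene-5,8-dione
Conditions: Dess–Martin periodinane, NaHCO3, CH2Cl2, 0 °C to rt
Reagents that add atoms: none
Why: Dess–Martin oxidation; the C11 hydroxyl is the only oxidisable one because the C9 alcohol is tertiary, so the C11 carbonyl is installed without a protecting group.

Step 14
Reactants: 20 (1R,3aR,8aR)-1-hydroxy-3a,6-dimethyl-1-(propan-2-yl)-1,2,3,3a,4,8a-hexahydroazulene-5,8-dione
Product: 21 (1R,3aR,8S,8aS)-1,8-dihydroxy-3a,6-dimethyl-1-(propan-2-yl)-2,3,3a,4,8,8a-hexahydroazulen-5(1H)-one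
Conditions: Me4NBH(OAc)3, MeCN/AcOH (1:1), −30 to −20 °C
Reagents that add atoms: none
Why: Evans–Saksena reduction: the acetoxyborohydride exchanges a ligand with the C9 hydroxyl and delivers hydride through a six-membered transition state to the only ketone beta to it, so the C11 carbonyl is left alone. The C9 oxygen lies on the methyl-bearing face, so hydride should enter C4 on that face and the hydroxyl should end on the opposite one, cis to H5 as in the target; an external hydride would be pushed to the other face by the angular methyl.

Step 15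
Reactants: 21 (1R,3aR,8S,8aS)-1,8-dihydroxy-3a,6-dimethyl-1-(propan-2-yl)-2,3,3a,4,8,8a-hexahydroazulen-5(1H)-one
Product: 22 (1R,3aR,8S,8aS)-8-(tert-butyldimethylsilyloxy)-1-hydroxy-3a,6-dimethyl-1-(propan-2-yl)-2,3,3a,4,8,8a-hexahydroazulen-5(1H)-one
Conditions: TBSOTf (1.1 equiv), 2,6-lutidine, CH2Cl2, −78 °C
Reagents that add atoms: tert-butyldimethylsilyl trifluoromethanesulfonate, CC(C)(C)[Si](C)(C)OS(=O)(=O)C(F)(F)F
Why: Silylation with a silyl triflate; at −78 °C the secondary allylic C4 hydroxyl should react far faster than the tertiary C9 hydroxyl beside the isopropyl group.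

Step 16
Reactants: 23 4-hydroxybenzoic acid
Product: 24 tert-butyldimethylsilyl 4-(tert-butyldimethylsilyloxy)benzoate
Conditions: TBSCl (2.5 equiv), imidazole, DMF, rt
Reagents that add atoms: tert-butyldimethylsilyl chloride, CC(C)(C)[Si](C)(C)Cl
Why: Imidazole-promoted silylation of both the phenol and the carboxylic acid.

Step 17
Reactants: 24 tert-butyldimethylsilyl 4-(tert-butyldimethylsilyloxy)benzoate
Product: 25 4-(tert-butyldimethylsilyloxy)benzoyl chloride
Conditions: (COCl)2, DMF (cat.), CH2Cl2, 0 °C to rt
Reagents that add atoms: oxalyl chloride, ClC(=O)C(Cl)=O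
Why: Silyl esters are converted directly into acid chlorides by oxalyl chloride with catalytic DMF (Vilsmeier-type activation) under neutral conditions, which leave the aryl silyl ether intact.

Step 18
Reactants: 22 (1R,3aR,8S,8aS)-8-(tert-butyldimethylsilyloxy)-1-hydroxy-3a,6-dimethyl-1-(propan-2-yl)-2,3,3a,4,8,8a-hexahydroazulen-5(1H)-one; 25 4-(tert-butyldimethylsilyloxy)benzoyl chloride
Product: 26 (1R,3aR,8S,8aS)-8-(tert-butyldimethylsilyloxy)-3a,6-dimethyl-5-oxo-1-(propan-2-yl)-1,2,3,3a,4,5,8,8a-octahydroazulen-1-yl 4-(tert-butyldimethylsilyloxy)benzoate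
Conditions: LiN(SiMe3)2 (1.1 equiv), THF, −78 °C; 25 (1.5 equiv), −78 to −20 °C
Reagents that add atoms: none
Why: Acylation of a lithium alkoxide by an acid chloride; O–H deprotonation is faster than enolisation and lithium tertiary alkoxides are poor bases toward ketones. The C4 oxygen is masked, so the C9 alkoxide is the only acyl acceptor.

Step 19
Reactants: 26 (1R,3aR,8S,8aS)-8-(tert-butyldimethylsilyloxy)-3a,6-dimethyl-5-oxo-1-(propan-2-yl)-1,2,3,3a,4,5,8,8a-octahydroazulen-1-yl 4-(tert-butyldimethylsilyloxy)benzoate
Product: 27 (1R,3aR,8S,8aS)-8-hydroxy-3a,6-dimethyl-5-oxo-1-(propan-2-yl)-1,2,3,3a,4,5,8,8a-octahydroazulen-1-yl 4-hydroxybenzoate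
Conditions: HF·pyridine, pyridine/THF, 0 °C to rt
Reagents that add atoms: none
Why: Fluoride-assisted cleavage of the aryl and the secondary silyl ether; no free alkoxide is formed under these buffered conditions, so the tertiary ester should not migrate to the C4 oxygen.

## Compound list

1 | prop-2-yn-1-ol | C#CCO | starting material
2 | isopropylmagnesium chloride | CC(C)[Mg]Cl | starting material
3 | 3-methyl-2-methylidenebutan-1-ol | C=C(CO)C(C)C | intermediate
4 | [(2R)-2-(propan-2-yl)oxiran-2-yl]methanol | OC[C@]1(C(C)C)CO1 | intermediate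
5 | (2-methylprop-2-en-1-yl)magnesium chloride | C=C(C)C[Mg]Cl | starting material
6 | (2R)-5-methyl-2-(propan-2-yl)hex-5-ene-1,2-diol | OC[C@](O)(C(C)C)CCC(C)=C | intermediate
7 | (2R)-5-methyl-2-(propan-2-yl)-1,2-bis(triethylsilyloxy)hex-5-ene | CC[Si](CC)(CC)OC[C@](O[Si](CC)(CC)CC)(C(C)C)CCC(C)=C | intermediate
8 | (2R)-5-methyl-2-(propan-2-yl)-2-(triethylsilyloxy)hex-5-enal | O=C[C@](O[Si](CC)(CC)CC)(C(C)C)CCC(C)=C | intermediate
9 | 3-methylfuran | Cc1ccoc1 | starting material
10 | 2-bromo-3-methylfuran | Cc1ccoc1Br | intermediate
11 | (5-bromo-4-methylfuran-2-yl)lithium | [Li]c1cc(C)c(Br)o1 | intermediate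
12 | lithium (2R)-1-(5-bromo-4-methylfuran-2-yl)-5-methyl-2-(propan-2-yl)-2-(triethylsilyloxy)hex-5-en-1-olate (both C1 epimers) | [Li+].[O-]C(c1cc(C)c(Br)o1)[C@](O[Si](CC)(CC)CC)(C(C)C)CCC(C)=C | intermediate
13 | (2R)-5-methyl-1-(4-methylfuran-2-yl)-2-(propan-2-yl)-2-(triethylsilyloxy)hex-5-en-1-ol (both C1 epimers) | Cc1coc(C(O)[C@](O[Si](CC)(CC)CC)(C(C)C)CCC(C)=C)c1 | intermediate
14 | 2-[(3R)-2,6-dimethyl-3-(triethylsilyloxy)hept-6-en-3-yl]-6-hydroxy-5-methyl-2H-pyran-3(6H)-one (mixture at ring C2 and C6) | OC1OC(C(=O)C=C1C)[C@](O[Si](CC)(CC)CC)(C(C)C)CCC(C)=C | intermediate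
15 | 6-acetoxy-2-[(3R)-2,6-dimethyl-3-(triethylsilyloxy)hept-6-en-3-yl]-5-methyl-2H-pyran-3(6H)-one (mixture at ring C2 and C6) | CC(=O)OC1OC(C(=O)C=C1C)[C@](O[Si](CC)(CC)CC)(C(C)C)CCC(C)=C | intermediate
16 | 2-[(3R)-2,6-dimethyl-3-(triethylsilyloxy)hept-6-en-3-yl]-5-methylpyrylium-3-olate | CC1=C[O+]=C(C([O-])=C1)[C@](O[Si](CC)(CC)CC)(C(C)C)CCC(C)=C | intermediate
17 | (1R,3aR,5S,8aS)-3a,6-dimethyl-1-(propan-2-yl)-1-(triethylsilyloxy)-2,3,3a,4-tetrahydro-1H-5,8a-epoxyazulen-8(5H)-one (oxygen bridge from C5 to C11, C4 ketone) | CC1=CC(=O)[C@]2(O3)[C@](C)(CC[C@@]2(O[Si](CC)(CC)CC)C(C)C)C[C@@H]13 | intermediate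
18 | (1R,3aR,5S,8aR)-5-hydroxy-3a,6-dimethyl-1-(propan-2-yl)-1-(triethylsilyloxy)-2,3,3a,4,5,8a-hexahydroazulen-8(1H)-one | CC1=CC(=O)[C@@H]2[C@](C)(CC[C@@]2(O[Si](CC)(CC)CC)C(C)C)C[C@@H]1O | intermediate
19 | (1R,3aR,5S,8aR)-1,5-dihydroxy-3a,6-dimethyl-1-(propan-2-yl)-2,3,3a,4,5,8a-hexahydroazulen-8(1H)-one | CC1=CC(=O)[C@@H]2[C@](C)(CC[C@@]2(O)C(C)C)C[C@@H]1O | intermediate
20 | (1R,3aR,8aR)-1-hydroxy-3a,6-dimethyl-1-(propan-2-yl)-1,2,3,3a,4,8a-hexahydroazulene-5,8-dione | CC1=CC(=O)[C@@H]2[C@](C)(CC[C@@]2(O)C(C)C)CC1=O | intermediate
21 | (1R,3aR,8S,8aS)-1,8-dihydroxy-3a,6-dimethyl-1-(propan-2-yl)-2,3,3a,4,8,8a-hexahydroazulen-5(1H)-one | CC1=C[C@H](O)[C@@H]2[C@](C)(CC[C@@]2(O)C(C)C)CC1=O | intermediate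
22 | (1R,3aR,8S,8aS)-8-(tert-butyldimethylsilyloxy)-1-hydroxy-3a,6-dimethyl-1-(propan-2-yl)-2,3,3a,4,8,8a-hexahydroazulen-5(1H)-one | CC1=C[C@H](O[Si](C)(C)C(C)(C)C)[C@@H]2[C@](C)(CC[C@@]2(O)C(C)C)CC1=O | intermediate
23 | 4-hydroxybenzoic acid | OC(=O)c1ccc(O)cc1 | starting material
24 | tert-butyldimethylsilyl 4-(tert-butyldimethylsilyloxy)benzoate | CC(C)(C)[Si](C)(C)OC(=O)c1ccc(O[Si](C)(C)C(C)(C)C)cc1 | intermediate
25 | 4-(tert-butyldimethylsilyloxy)benzoyl chloride | ClC(=O)c1ccc(O[Si](C)(C)C(C)(C)C)cc1 | intermediate
26 | (1R,3aR,8S,8aS)-8-(tert-butyldimethylsilyloxy)-3a,6-dimethyl-5-oxo-1-(propan-2-yl)-1,2,3,3a,4,5,8,8a-octahydroazulen-1-yl 4-(tert-butyldimethylsilyloxy)benzoate | CC1=C[C@H](O[Si](C)(C)C(C)(C)C)[C@@H]2[C@](C)(CC[C@@]2(OC(=O)c2ccc(O[Si](C)(C)C(C)(C)C)cc2)C(C)C)CC1=O | intermediate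
27 | (1R,3aR,8S,8aS)-8-hydroxy-3a,6-dimethyl-5-oxo-1-(propan-2-yl)-1,2,3,3a,4,5,8,8a-octahydroazulen-1-yl 4-hydroxybenzoate | CC1=C[C@H](O)[C@@H]2[C@](C)(CC[C@@]2(OC(=O)c2ccc(O)cc2)C(C)C)CC1=O | target

## Step count and risks

Total step count: 19. Longest linear sequence: 16 steps (steps 1–5, 7–15, 18 and 19); steps 6, 16 and 17 are side branches.

**Step 10 (key step).** The most likely failure is poor facial selectivity, the alkene adding to the pyrylium face that puts the isopropyl group cis to the C6 methyl. The preference rests on a steric difference between a silyloxy and an isopropyl group at a fully substituted carbon and is opposed by dipole repulsion between the silyloxy and oxido oxygens. The fallback replaces steric control by a hydrogen bond. It sets out from 13: Bu4NF should give (2R)-5-methyl-1-(4-methylfuran-2-yl)-2-(propan-2-yl)hex-5-ene-1,2-diol F1. Buffered NBS oxidation should give the dihydroxypyranone F2, and Ac2O/pyridine should acylate only the anomeric hydroxyl to give the hydroxy acetate F3. DBU in MeCN should then give the hydroxy cycloadduct F4. The free tertiary hydroxyl can hydrogen-bond to the oxido oxygen and so lock the wanted rotamer; capture of the ylide by this hydroxyl would need a bridgehead enolate and is not open under base. SmI2 in THF/MeOH on F4 returns to the route at 19.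

**Step 11.** The most likely failure is protonation of the samarium enolate on the wrong face of C5, giving the cis-fused ketone, because C5 is flanked on both faces by fully substituted carbons. The fallback replaces kinetic protonation by equilibration. It sets out from 17: the cis-fused hydroxy enone F5 formed by SmI2 is desilylated with HF·pyridine to the cis-fused diol F6, which is equilibrated with catalytic DBU in toluene. Only the trans-fused isomer can hold a hydrogen bond between the C9 hydroxyl and the C4 carbonyl, which should draw the mixture to 19, where the route is rejoined.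

**Step 14.** The most likely failure is slow ligand exchange at the hindered tertiary hydroxyl, so that undirected or conjugate reduction of the enedione competes. The fallback ties the hydride to the C9 oxygen through silicon. It sets out from 20: chlorodiisopropylsilane and imidazole should give the diisopropylsilyl ether F7. Catalytic SnCl4 should trigger intramolecular hydrosilylation of the C4 ketone to the cyclic silylene F8, and HF·pyridine then releases 21.

**Step 18.** The most likely failure is enolisation of the C11 ketone by the tertiary alkoxide (proton transfer from C10) while O-acylation of the hindered alkoxide is slow. The fallback removes the ketone for the acylation. It sets out from 22: NaBH4/CeCl3·7H2O should give the C11 alcohol F9 (both epimers), and Et3SiCl/imidazole should silylate only this secondary hydroxyl to give F10. KN(SiMe3)2 and 25 should give the ester F11, PPTS in MeOH should remove the triethylsilyl group to give F12, and Dess–Martin oxidation returns to the route at 26.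

**Step 7.** The most likely failure is migration of the triethylsilyl group from the tertiary oxygen to the new secondary lithium alkoxide during the exchange period. The fallback reaches the carbinol by acylation and reduction. It sets out from 8: NaClO2/NaH2PO4 with 2-methylbut-2-ene should give the acid F13, and N,O-dimethylhydroxylamine with a carbodiimide the amide F14. Addition of 11, then t-BuLi and a proton quench, should give the furyl ketone F15. NaBH4/CeCl3·7H2O then gives 13, where the route is rejoined.

## Further compounds

F1 | step 10 | (2R)-5-methyl-1-(4-methylfuran-2-yl)-2-(propan-2-yl)hex-5-ene-1,2-diol (both C1 epimers) | Cc1coc(C(O)[C@](O)(C(C)C)CCC(C)=C)c1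
F2 | step 10 | 6-hydroxy-2-[(3R)-3-hydroxy-2,6-dimethylhept-6-en-3-yl]-5-methyl-2H-pyran-3(6H)-one | OC1OC(C(=O)C=C1C)[C@](O)(C(C)C)CCC(C)=C
F3 | step 10 | 6-acetoxy-2-[(3R)-3-hydroxy-2,6-dimethylhept-6-en-3-yl]-5-methyl-2H-pyran-3(6H)-one | CC(=O)OC1OC(C(=O)C=C1C)[C@](O)(C(C)C)CCC(C)=C
F4 | step 10 | (1R,3aR,5S,8aS)-1-hydroxy-3a,6-dimethyl-1-(propan-2-yl)-2,3,3a,4-tetrahydro-1H-5,8a-epoxyazulen-8(5H)-one | CC1=CC(=O)[C@]2(O3)[C@](C)(CC[C@@]2(O)C(C)C)C[C@@H]13
F5 | step 11 | (1R,3aR,5S,8aS)-5-hydroxy-3a,6-dimethyl-1-(propan-2-yl)-1-(triethylsilyloxy)-2,3,3a,4,5,8a-hexahydroazulen-8(1H)-one (cis-fused C5 epimer of 18) | CC1=CC(=O)[C@H]2[C@](C)(CC[C@@]2(O[Si](CC)(CC)CC)C(C)C)C[C@@H]1O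
F6 | step 11 | (1R,3aR,5S,8aS)-1,5-dihydroxy-3a,6-dimethyl-1-(propan-2-yl)-2,3,3a,4,5,8a-hexahydroazulen-8(1H)-one (cis-fused C5 epimer of 19) | CC1=CC(=O)[C@H]2[C@](C)(CC[C@@]2(O)C(C)C)C[C@@H]1O
F7 | step 14 | (1R,3aR,8aR)-1-[di(propan-2-yl)silyloxy]-3a,6-dimethyl-1-(propan-2-yl)-1,2,3,3a,4,8a-hexahydroazulene-5,8-dione | CC1=CC(=O)[C@@H]2[C@](C)(CC[C@@]2(O[SiH](C(C)C)C(C)C)C(C)C)CC1=O
F8 | step 14 | cyclic di(propan-2-yl)silylene derivative of 21 (silicon bridging the C4 and C9 oxygens) | CC1=C[C@H](O3)[C@@H]2[C@](C)(CC[C@@]2(O[Si]3(C(C)C)C(C)C)C(C)C)CC1=O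
F9 | step 18 | (1R,3aR,8S,8aS)-8-(tert-butyldimethylsilyloxy)-3a,6-dimethyl-1-(propan-2-yl)-1,2,3,3a,4,5,8,8a-octahydroazulene-1,5-diol (both C5 epimers) | CC1=C[C@H](O[Si](C)(C)C(C)(C)C)[C@@H]2[C@](C)(CC[C@@]2(O)C(C)C)CC1O
F10 | step 18 | (1R,3aR,8S,8aS)-8-(tert-butyldimethylsilyloxy)-3a,6-dimethyl-1-(propan-2-yl)-5-(triethylsilyloxy)-1,2,3,3a,4,5,8,8a-octahydroazulen-1-ol | CC1=C[C@H](O[Si](C)(C)C(C)(C)C)[C@@H]2[C@](C)(CC[C@@]2(O)C(C)C)CC1O[Si](CC)(CC)CC
F11 | step 18 | (1R,3aR,8S,8aS)-8-(tert-butyldimethylsilyloxy)-3a,6-dimethyl-1-(propan-2-yl)-5-(triethylsilyloxy)-1,2,3,3a,4,5,8,8a-octahydroazulen-1-yl 4-(tert-butyldimethylsilyloxy)benzoate | CC1=C[C@H](O[Si](C)(C)C(C)(C)C)[C@@H]2[C@](C)(CC[C@@]2(OC(=O)c2ccc(O[Si](C)(C)C(C)(C)C)cc2)C(C)C)CC1O[Si](CC)(CC)CC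
F12 | step 18 | (1R,3aR,8S,8aS)-8-(tert-butyldimethylsilyloxy)-5-hydroxy-3a,6-dimethyl-1-(propan-2-yl)-1,2,3,3a,4,5,8,8a-octahydroazulen-1-yl 4-(tert-butyldimethylsilyloxy)benzoate | CC1=C[C@H](O[Si](C)(C)C(C)(C)C)[C@@H]2[C@](C)(CC[C@@]2(OC(=O)c2ccc(O[Si](C)(C)C(C)(C)C)cc2)C(C)C)CC1O
F13 | step 7 | (2R)-5-methyl-2-(propan-2-yl)-2-(triethylsilyloxy)hex-5-enoic acid | OC(=O)[C@](O[Si](CC)(CC)CC)(C(C)C)CCC(C)=C
F14 | step 7 | (2R)-N-methoxy-N,5-dimethyl-2-(propan-2-yl)-2-(triethylsilyloxy)hex-5-enamide | CON(C)C(=O)[C@](O[Si](CC)(CC)CC)(C(C)C)CCC(C)=C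
F15 | step 7 | (2R)-5-methyl-1-(4-methylfuran-2-yl)-2-(propan-2-yl)-2-(triethylsilyloxy)hex-5-en-1-one | Cc1coc(C(=O)[C@](O[Si](CC)(CC)CC)(C(C)C)CCC(C)=C)c1
A1 | alternative 1 | 6-ethenyl-7-methyl-1,4-dioxaspiro[4.4]non-6-ene | C=CC1=C(C)CCC12OCCO2
A2 | alternative 1 | methyl 3-(tert-butyldimethylsilyloxy)-2-diazobut-3-enoate | COC(=O)C(=[N+]=[N-])C(=C)O[Si](C)(C)C(C)(C)C
A3 | alternative 1 | bicyclic cycloheptadiene with C11 silyl enol ether, C2 methyl ester, C4–C5 alkene and C9 ketal | COC(=O)C1=C(O[Si](C)(C)C(C)(C)C)C[C@@]2(C)CCC3(OCCO3)C2=CC1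
A4 | alternative 2 | 3-methylcyclopent-2-en-1-one | CC1=CC(=O)CC1
A5 | alternative 2 | (Z)-3-iodobut-2-enal | C/C(I)=C/C=O
A6 | alternative 2 | cyclopentanone carrying the Z iodoalkenyl carbinol at C5 and methyl plus 1-(trimethylsilyl)vinyl at C6 | C/C(I)=C/[C@H](O)[C@@H]1[C@](C)(CCC1=O)C([Si](C)(C)C)=C
A7 | alternative 3 | 3-(4-methyl-3-oxopentyl)cyclohept-2-en-1-one | CC(C)C(=O)CCC1=CC(=O)CCCC1
A8 | alternative 3 | trans-fused bicyclo[5.3.0]decanone with C4 ketone, angular methyl and C9 tertiary alcohol bearing isopropyl | O=C1CCCC[C@@]2(C)CC[C@@](O)(C(C)C)[C@H]12
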